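**Retrosynthetic overview**

1. The target comes from the fully assembled skeleton by one-pot removal of an aryl silyl ether and a diol acetonide.
2. The C4'–C5' bond is made by nickel-electrocatalytic decarboxylative alkenylation (chromene-bearing E-alkenyl iodide plus a dioxolane carboxylic acid). The C6'–C7' bond is made by photoredox/nickel decarboxylative alkenylation of L-tartaric acid acetonide with (E)-1-iodo-2,6-dimethylhepta-1,5-diene. Both carbinol centres relay from L-tartrate through the trans-dioxolane.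
3. The alkenyl iodide comes from hydrozirconation/iodination of a 2-alkyne on the chromene; the chromene comes from photochemical closure of the O1–C8a bond of an E-styrenyl tertiary carbinol carrying an ortho C–F bond; that carbinol comes from a Heck coupling.
4. The carbinol partner comes from (S)-linalool (source of C2; its C–O bond is never broken) by ozonolysis, alkyne homologation and methylation. The aryl iodide comes from 4-fluoro-3-methylphenol and the dienyl iodide from 6-methylhept-5-en-2-one.
5. Rings: the benzene ring and the dioxolane are bought; the pyran ring is the only ring formed (step 7); the dioxolane is opened in the last step.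

Assumption: commercial (S)-(+)-linalool is used and its enantiomeric purity sets the ee at C2; side-chain carbons are numbered C1' to C12' outward from chromene C2.

**Route**

Step 1
Reactants: 1 (S)-(+)-linalool
Product: 4 (5S)-5-ethenyl-5-methyloxolan-2-ol (anomer mixture), via ozonide 2 (not isolated), via hydroxy aldehyde 3 (not isolated)
Conditions: O3 (1.0 equiv), CH2Cl2, −78 °C; then Me2S, −78 °C to rt
Reagents that add atoms: ozone, [O-][O+]=O
Why: Chemoselective ozonolysis, in which ozone attacks the electron-rich trisubstituted alkene much faster than the monosubstituted vinyl group and the γ-hydroxy aldehyde closes to the lactol, leaving the carbinol stereocentre untouched.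

Step 2
Reactants: 4 (5S)-5-ethenyl-5-methyloxolan-2-ol
Product: 5 (3S)-3-methylhept-1-en-6-yn-3-ol
Conditions: dimethyl (1-diazo-2-oxopropyl)phosphonate, K2CO3, MeOH, 0 °C to rt
Reagents that add atoms: dimethyl (1-diazo-2-oxopropyl)phosphonate, CC(=O)C(=[N+]=[N-])P(=O)(OC)OC
Why: Ohira–Bestmann (Seyferth–Gilbert) homologation acts on the open-chain aldehyde in equilibrium with the lactol and adds the terminal alkyne carbon under carbonate conditions that leave the tertiary allylic alcohol intact.

Step 3
Reactants: 5 (3S)-3-methylhept-1-en-6-yn-3-ol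
Product: 7 (3S)-3-methyloct-1-en-6-yn-3-ol, via dilithio alkoxide acetylide 6 (not isolated)
Conditions: n-BuLi (2.1 equiv), THF, −78 to 0 °C; then MeI (1.05 equiv), −78 °C to rt
Reagents that add atoms: iodomethane, CI
Why: Alkylation of a lithium acetylide, in which the acetylide carbon of the dianion is methylated much faster than the hindered tertiary lithium alkoxide; capping the alkyne also prevents alkynylation in the Heck step.

Step 4
Reactants: 8 4-fluoro-3-methylphenol
Product: 9 (4-fluoro-3-methylphenoxy)tri(propan-2-yl)silane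
Conditions: i-Pr3SiCl, imidazole, DMF, rt
Reagents that add atoms: chlorotri(propan-2-yl)silane, CC(C)[Si](Cl)(C(C)C)C(C)C
Why: Standard phenol silylation; the bulky silyl group is meant to survive the later base, palladium, zirconium and electrochemical steps and shields the positions ortho to oxygen from lithiation.

Step 5
Reactants: 9 (4-fluoro-3-methylphenoxy)tri(propan-2-yl)silane
Product: 11 (4-fluoro-3-iodo-5-methylphenoxy)tri(propan-2-yl)silane, via aryllithium 10 (not isolated)
Conditions: s-BuLi, THF, −78 °C; then I2, −78 °C to rt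
Reagents that add atoms: iodine, II
Why: Directed ortho-metalation, in which fluorine is the strongest acidifying group and C5–H is the only hydrogen ortho to it, so the iodide lands on the carbon that becomes chromene C4a.

Step 6
Reactants: 7 (3S)-3-methyloct-1-en-6-yn-3-ol; 11 (4-fluoro-3-iodo-5-methylphenoxy)tri(propan-2-yl)silane
Product: 12 (1E,3S)-1-{2-fluoro-3-methyl-5-[tri(propan-2-yl)silyloxy]phenyl}-3-methyloct-1-en-6-yn-3-ol
Conditions: Pd(OAc)2 (5 mol %), n-Bu4NCl, NaHCO3, DMF, 50 °C
Reagents that add atoms: none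
Why: Mizoroki–Heck reaction, in which aryl–palladium adds to the terminal vinyl carbon and β-hydride elimination can only come from the benzylic CH2 (the carbinol carbon has no hydrogen), giving the E-styrene while C–F, the internal alkyne and the carbinol centre are not involved.

Step 7
Reactants: 12 (1E,3S)-1-{2-fluoro-3-methyl-5-[tri(propan-2-yl)silyloxy]phenyl}-3-methyloct-1-en-6-yn-3-ol
Product: 14 {[(2S)-2,8-dimethyl-2-(pent-3-yn-1-yl)-2H-chromen-6-yl]oxy}tri(propan-2-yl)silane, via Z-alkene 13 (not isolated)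
Conditions: 9-mesityl-3,6-di-tert-butyl-10-phenylacridinium tetrafluoroborate (5 mol %), K3PO4 (2 equiv), ClCH2CH2Cl (0.02 M), 450 nm LEDs, 25 °C, N2
Reagents that add atoms: none
Why: Proposed new method: a photoredox E-to-Z isomerisation/cation-radical-accelerated intramolecular SNAr etherification, in which the excited acridinium oxidises the silyloxystyrene to its radical cation, whose weakened C=C bond (and the back-electron-transfer triplet) lets E and Z interconvert, only the Z form can place the tertiary hydroxyl over the C–F carbon (para to the silyloxy group, where the radical cation is most electrophilic), and ipso attack, deprotonation, reduction by the acridine radical and loss of fluoride (trapped as KF) close the pyran ring redox-neutrally with the carbinol C–O bond intact, hence retention at C2; the closest known chemistry is cation-radical-accelerated SNAr of electron-rich fluoroarenes with azole, amine and carboxylic acid nucleophiles, together with photocatalytic E-to-Z isomerisation/cyclisation cascades.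

Step 8
Reactants: 14 {[(2S)-2,8-dimethyl-2-(pent-3-yn-1-yl)-2H-chromen-6-yl]oxy}tri(propan-2-yl)silane
Product: 16 {[(2S)-2-[(3E)-4-iodopent-3-en-1-yl]-2,8-dimethyl-2H-chromen-6-yl]oxy}tri(propan-2-yl)silane, via alkenyl–ZrCp2Cl complex 15 (not isolated)
Conditions: Cp2Zr(H)Cl (2.0 equiv), THF, 45 °C; then I2, 0 °C
Reagents that add atoms: iodine, II
Why: Schwartz hydrozirconation is a syn addition that, after equilibration with excess reagent, puts zirconium on the less hindered methyl-bearing alkyne carbon (about 9:1 expected), and iodinolysis with retention gives the E-iodide with iodine trans to the chain.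

Step 9
Reactants: 17 6-methylhept-5-en-2-one
Product: 21 6-methylhept-5-en-1-yne, via lithium enolate 18 (not isolated), via enol phosphate 19 (not isolated), via lithium acetylide 20 (not isolated)
Conditions: LiN(i-Pr)2 (1.05 equiv), THF, −78 °C; ClP(O)(OEt)2; then LiN(i-Pr)2 (2.3 equiv), −78 °C to rt; H2O
Reagents that add atoms: none
Why: Negishi one-pot conversion of a methyl ketone into a terminal alkyne by kinetic enolate O-phosphorylation followed by base-induced elimination of diethyl phosphate.

Step 10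
Reactants: 21 6-methylhept-5-en-1-yne
Product: 23 (1E)-1-iodo-2,6-dimethylhepta-1,5-diene, via alkenylalane 22 (not isolated)
Conditions: Me3Al (2 equiv), Cp2ZrCl2 (0.25 equiv), CH2Cl2, 0 °C to rt; then I2, THF, −30 to 0 °C
Reagents that add atoms: trimethylaluminium, C[Al](C)C; iodine, II
Why: Zirconium-catalysed Negishi carboalumination adds Me and Al syn with aluminium on the terminal carbon, and iodinolysis with retention gives the E-alkenyl iodide.

Step 11
Reactants: 24 dimethyl (4R,5R)-2,2-dimethyl-1,3-dioxolane-4,5-dicarboxylate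
Product: 26 (4R,5R)-2,2-dimethyl-1,3-dioxolane-4,5-dicarboxylic acid, via dipotassium salt 25 (not isolated)
Conditions: KOH (2.2 equiv), MeOH/H2O, rt; then 1 M HCl to pH 2, 0 °C
Reagents that add atoms: potassium hydroxide, [K+].[OH-]
Why: Ester saponification, with the trans-dioxolane being the thermodynamically preferred arrangement so both bought stereocentres are kept.

Step 12
Reactants: 26 (4R,5R)-2,2-dimethyl-1,3-dioxolane-4,5-dicarboxylic acid; 23 (1E)-1-iodo-2,6-dimethylhepta-1,5-diene
Product: 27 (4R,5S)-5-[(1E)-2,6-dimethylhepta-1,5-dien-1-yl]-2,2-dimethyl-1,3-dioxolane-4-carboxylic acid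
Conditions: 26 (3 equiv), Ir[dF(CF3)ppy]2(dtbbpy)PF6 (1 mol %), NiCl2·glyme (5 mol %), dtbbpy (5 mol %), DBU (6 equiv), DMSO, 450 nm LEDs, rt
Reagents that add atoms: none
Why: Photoredox/nickel dual-catalysed decarboxylative alkenylation, in which the excited iridium complex oxidises one carboxylate, CO2 loss gives the dioxolanyl radical, and alkenyl–nickel from 23 captures it on the face trans to the neighbouring bought centre, setting C6' by substrate control from L-tartrate; the threefold excess of cheap 26 keeps double alkenylation low and the remaining carboxylate carbon cannot epimerise.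

Step 13
Reactants: 27 (4R,5S)-5-[(1E)-2,6-dimethylhepta-1,5-dien-1-yl]-2,2-dimethyl-1,3-dioxolane-4-carboxylic acid; 16 {[(2S)-2-[(3E)-4-iodopent-3-en-1-yl]-2,8-dimethyl-2H-chromen-6-yl]oxy}tri(propan-2-yl)silane
Product: 29 {[(2S)-2-[(3E)-4-{(4S,5S)-5-[(1E)-2,6-dimethylhepta-1,5-dien-1-yl]-2,2-dimethyl-1,3-dioxolan-4-yl}pent-3-en-1-yl]-2,8-dimethyl-2H-chromen-6-yl]oxy}tri(propan-2-yl)silane, via N-hydroxyphthalimide ester 28 (not isolated)
Conditions: N-hydroxyphthalimide, i-PrN=C=N-i-Pr, DMAP (cat.), CH2Cl2, rt; concentrate; then 16 (limiting), NiCl2·6H2O (20 mol %), 2,2'-bipyridine (20 mol %), AgNO3 (0.3 equiv), DMF, Mg anode/RVC cathode, constant current, rt, dark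
Reagents that add atoms: none
Why: Nickel-electrocatalytic decarboxylative alkenylation (reductive cross-electrophile coupling) of the redox-active ester, in which reduction of 28 releases CO2 and phthalimide and the planar C5' radical is trapped by alkenyl–nickel from 16 on the face trans to the C6' dienyl group (itself set from L-tartrate), with retention of the alkenyl geometry; running in the dark keeps the 2H-chromene from being photoexcited.

Step 14
Reactants: 29 {[(2S)-2-[(3E)-4-{(4S,5S)-5-[(1E)-2,6-dimethylhepta-1,5-dien-1-yl]-2,2-dimethyl-1,3-dioxolan-4-yl}pent-3-en-1-yl]-2,8-dimethyl-2H-chromen-6-yl]oxy}tri(propan-2-yl)silane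
Product: 31 (2S)-2-[(3E,5S,6S,7E)-5,6-dihydroxy-4,8,12-trimethyltrideca-3,7,11-trien-1-yl]-2,8-dimethyl-2H-chromen-6-ol (target), via phenol acetonide 30 (not isolated)
Conditions: n-Bu4NF, AcOH, THF, 0 °C; then AcOH/H2O (4:1), 40 °C
Reagents that add atoms: none
Why: Buffered fluoride desilylation of the aryl silyl ether followed by mild acetic acid hydrolysis of the acetonide, which cleaves only the O–CMe2 bonds and so leaves the allylic C–O bonds, the alkenes and all three stereocentres untouched.

**Compound list**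

1 | (S)-(+)-linalool, (3S)-3,7-dimethylocta-1,6-dien-3-ol | C=C[C@@](C)(O)CCC=C(C)C | starting material
2 | (3S)-5-(5,5-dimethyl-1,2,4-trioxolan-3-yl)-3-methylpent-1-en-3-ol (ozonide) | C=C[C@@](C)(O)CCC1OOC(C)(C)O1 | intermediate (not isolated)
3 | (4S)-4-hydroxy-4-methylhex-5-enal | C=C[C@@](C)(O)CCC=O | intermediate (not isolated)
4 | (5S)-5-ethenyl-5-methyloxolan-2-ol (anomer mixture) | C=C[C@]1(C)CCC(O)O1 | intermediate
5 | (3S)-3-methylhept-1-en-6-yn-3-ol | C=C[C@@](C)(O)CCC#C | intermediate
6 | dilithium salt of 5 (lithium alkoxide, lithium acetylide) | C=C[C@@](C)(O[Li])CCC#C[Li] | intermediate (not isolated)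
7 | (3S)-3-methyloct-1-en-6-yn-3-ol | C=C[C@@](C)(O)CCC#CC | intermediate
8 | 4-fluoro-3-methylphenol | Cc1cc(O)ccc1F | starting material
9 | (4-fluoro-3-methylphenoxy)tri(propan-2-yl)silane | Cc1cc(O[Si](C(C)C)(C(C)C)C(C)C)ccc1F | intermediate
10 | {2-fluoro-3-methyl-5-[tri(propan-2-yl)silyloxy]phenyl}lithium | Cc1cc(O[Si](C(C)C)(C(C)C)C(C)C)cc([Li])c1F | intermediate (not isolated)
11 | (4-fluoro-3-iodo-5-methylphenoxy)tri(propan-2-yl)silane | Cc1cc(O[Si](C(C)C)(C(C)C)C(C)C)cc(I)c1F | intermediate
12 | (1E,3S)-1-{2-fluoro-3-methyl-5-[tri(propan-2-yl)silyloxy]phenyl}-3-methyloct-1-en-6-yn-3-ol | CC#CCC[C@](C)(O)/C=C/c1cc(O[Si](C(C)C)(C(C)C)C(C)C)cc(C)c1F | intermediate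
13 | (1Z,3S)-1-{2-fluoro-3-methyl-5-[tri(propan-2-yl)silyloxy]phenyl}-3-methyloct-1-en-6-yn-3-ol | CC#CCC[C@](C)(O)/C=C\c1cc(O[Si](C(C)C)(C(C)C)C(C)C)cc(C)c1F | intermediate (not isolated)
14 | {[(2S)-2,8-dimethyl-2-(pent-3-yn-1-yl)-2H-chromen-6-yl]oxy}tri(propan-2-yl)silane | CC#CCC[C@@]1(C)C=Cc2cc(O[Si](C(C)C)(C(C)C)C(C)C)cc(C)c2O1 | intermediate
15 | chlorobis(cyclopentadienyl)[(2E)-5-{(2S)-2,8-dimethyl-6-[tri(propan-2-yl)silyloxy]-2H-chromen-2-yl}pent-2-en-2-yl]zirconium | Cl[Zr](C1C=CC=C1)(C1C=CC=C1)/C(C)=C/CC[C@@]1(C)C=Cc2cc(O[Si](C(C)C)(C(C)C)C(C)C)cc(C)c2O1 | intermediate (not isolated)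
16 | {[(2S)-2-[(3E)-4-iodopent-3-en-1-yl]-2,8-dimethyl-2H-chromen-6-yl]oxy}tri(propan-2-yl)silane | I/C(C)=C/CC[C@@]1(C)C=Cc2cc(O[Si](C(C)C)(C(C)C)C(C)C)cc(C)c2O1 | intermediate
17 | 6-methylhept-5-en-2-one | CC(=O)CCC=C(C)C | starting material
18 | lithium 6-methylhepta-1,5-dien-2-olate | C=C(O[Li])CCC=C(C)C | intermediate (not isolated)
19 | diethyl 6-methylhepta-1,5-dien-2-yl phosphate | C=C(CCC=C(C)C)OP(=O)(OCC)OCC | intermediate (not isolated)
20 | (6-methylhept-5-en-1-yn-1-yl)lithium | [Li]C#CCCC=C(C)C | intermediate (not isolated)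
21 | 6-methylhept-5-en-1-yne | C#CCCC=C(C)C | intermediate
22 | [(1E)-2,6-dimethylhepta-1,5-dien-1-yl]dimethylalane | C[Al](C)/C=C(\C)CCC=C(C)C | intermediate (not isolated)
23 | (1E)-1-iodo-2,6-dimethylhepta-1,5-diene | I/C=C(\C)CCC=C(C)C | intermediate
24 | dimethyl (4R,5R)-2,2-dimethyl-1,3-dioxolane-4,5-dicarboxylate (dimethyl 2,3-O-isopropylidene-L-tartrate) | COC(=O)[C@@H]1OC(C)(C)O[C@H]1C(=O)OC | starting material
25 | dipotassium (4R,5R)-2,2-dimethyl-1,3-dioxolane-4,5-dicarboxylate | [K+].[K+].[O-]C(=O)[C@@H]1OC(C)(C)O[C@H]1C([O-])=O | intermediate (not isolated)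
26 | (4R,5R)-2,2-dimethyl-1,3-dioxolane-4,5-dicarboxylic acid | OC(=O)[C@@H]1OC(C)(C)O[C@H]1C(O)=O | intermediate
27 | (4R,5S)-5-[(1E)-2,6-dimethylhepta-1,5-dien-1-yl]-2,2-dimethyl-1,3-dioxolane-4-carboxylic acid | OC(=O)[C@@H]1OC(C)(C)O[C@H]1/C=C(\C)CCC=C(C)C | intermediate
28 | 1,3-dioxoisoindolin-2-yl (4R,5S)-5-[(1E)-2,6-dimethylhepta-1,5-dien-1-yl]-2,2-dimethyl-1,3-dioxolane-4-carboxylate | O=C(ON1C(=O)c2ccccc2C1=O)[C@@H]1OC(C)(C)O[C@H]1/C=C(\C)CCC=C(C)C | intermediate (not isolated)
29 | {[(2S)-2-[(3E)-4-{(4S,5S)-5-[(1E)-2,6-dimethylhepta-1,5-dien-1-yl]-2,2-dimethyl-1,3-dioxolan-4-yl}pent-3-en-1-yl]-2,8-dimethyl-2H-chromen-6-yl]oxy}tri(propan-2-yl)silane | CC(C)=CCC/C(C)=C/[C@@H]1OC(C)(C)O[C@H]1/C(C)=C/CC[C@@]2(C)C=Cc3cc(O[Si](C(C)C)(C(C)C)C(C)C)cc(C)c3O2 | intermediate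
30 | (2S)-2-[(3E)-4-{(4S,5S)-5-[(1E)-2,6-dimethylhepta-1,5-dien-1-yl]-2,2-dimethyl-1,3-dioxolan-4-yl}pent-3-en-1-yl]-2,8-dimethyl-2H-chromen-6-ol | CC(C)=CCC/C(C)=C/[C@@H]1OC(C)(C)O[C@H]1/C(C)=C/CC[C@@]2(C)C=Cc3cc(O)cc(C)c3O2 | intermediate (not isolated)
31 | (2S)-2-[(3E,5S,6S,7E)-5,6-dihydroxy-4,8,12-trimethyltrideca-3,7,11-trien-1-yl]-2,8-dimethyl-2H-chromen-6-ol | CC(C)=CCC/C(C)=C/[C@H](O)[C@@H](O)/C(C)=C/CC[C@@]1(C)C=Cc2cc(O)cc(C)c2O1 | target

**Step count and risks**

Total step count: 14. Longest linear sequence: 8 steps (1, 2, 3, 6, 7, 8, 13, 14).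

The three steps most likely to fail:

Step 7 (proposed new ring closure). The E-to-Z step is uphill, an alcohol has not been shown as the nucleophile in this radical-cation substitution, the HF formed could ionise the tertiary allylic alcohol or cleave the silyl ether if the phosphate buffer is too slow, and any excitation of the product chromene could open the pyran ring and erode the ee at C2. The fallback uses known chemistry, sets out from 12 and comes back at 14. Triplet-sensitised E-to-Z isomerisation (Ir(ppy)3, 1 mol %, MeCN, 450 nm LEDs) gives the Z-alkene 13, which is isolated. Deprotonation with KN(SiMe3)2 and 18-crown-6 in THF gives the potassium alkoxide of 13 F1, which on warming to 60 °C closes the ring by thermal intramolecular SNAr at the C–F carbon to give 14.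

Step 12 (mono-alkenylation of the diacid). The risks are statistical double alkenylation, poor solubility of the carboxylate salts and a lower trans selectivity than assumed. The fallback sets out from 24 and comes back at 27, replacing the statistical coupling by a desymmetrised half-ester. KOH (1.0 equiv) in MeOH at 0 °C gives potassium (4R,5R)-5-(methoxycarbonyl)-2,2-dimethyl-1,3-dioxolane-4-carboxylate F2. Acidification gives (4R,5R)-5-(methoxycarbonyl)-2,2-dimethyl-1,3-dioxolane-4-carboxylic acid F3. The same photoredox/nickel decarboxylative alkenylation with 23 gives methyl (4R,5S)-5-[(1E)-2,6-dimethylhepta-1,5-dien-1-yl]-2,2-dimethyl-1,3-dioxolane-4-carboxylate F4. KOH in MeOH/H2O at 0 °C gives the potassium salt of 27 F5, and acidification gives 27.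

Step 13 (electrochemical coupling). A hindered α-methyl alkenyl iodide must meet a secondary α-oxy radical, and reduction of the iodide or decomposition of the activated ester may win. The fallback sets out from 16 (with 28 prepared from 27 as in step 13 but isolated) and comes back at 29, replacing the electroreductive cross-electrophile coupling by a decarboxylative Negishi-type coupling. Iodine–lithium exchange on 16 (t-BuLi, 2 equiv, Et2O, −78 °C) gives the alkenyllithium F6. ZnCl2 converts it into the alkenylzinc chloride F7. F7 is coupled with isolated 28 using Ni(acac)2 (10 mol %) and 2,2'-bipyridine in THF/DMF at rt to give 29 with the same trans control.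

**Further compounds**

F1 | step 7 | potassium (1Z,3S)-1-{2-fluoro-3-methyl-5-[tri(propan-2-yl)silyloxy]phenyl}-3-methyloct-1-en-6-yn-3-olate | [K+].CC#CCC[C@](C)([O-])/C=C\c1cc(O[Si](C(C)C)(C(C)C)C(C)C)cc(C)c1F
F2 | step 12 | potassium (4R,5R)-5-(methoxycarbonyl)-2,2-dimethyl-1,3-dioxolane-4-carboxylate | [K+].COC(=O)[C@@H]1OC(C)(C)O[C@H]1C([O-])=O
F3 | step 12 | (4R,5R)-5-(methoxycarbonyl)-2,2-dimethyl-1,3-dioxolane-4-carboxylic acid | COC(=O)[C@@H]1OC(C)(C)O[C@H]1C(O)=O
F4 | step 12 | methyl (4R,5S)-5-[(1E)-2,6-dimethylhepta-1,5-dien-1-yl]-2,2-dimethyl-1,3-dioxolane-4-carboxylate | COC(=O)[C@@H]1OC(C)(C)O[C@H]1/C=C(\C)CCC=C(C)C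
F5 | step 12 | potassium (4R,5S)-5-[(1E)-2,6-dimethylhepta-1,5-dien-1-yl]-2,2-dimethyl-1,3-dioxolane-4-carboxylate | [K+].[O-]C(=O)[C@@H]1OC(C)(C)O[C@H]1/C=C(\C)CCC=C(C)C
F6 | step 13 | [(2Z)-5-{(2S)-2,8-dimethyl-6-[tri(propan-2-yl)silyloxy]-2H-chromen-2-yl}pent-2-en-2-yl]lithium | [Li]/C(C)=C/CC[C@@]1(C)C=Cc2cc(O[Si](C(C)C)(C(C)C)C(C)C)cc(C)c2O1
F7 | step 13 | chloro[(2E)-5-{(2S)-2,8-dimethyl-6-[tri(propan-2-yl)silyloxy]-2H-chromen-2-yl}pent-2-en-2-yl]zinc | Cl[Zn]/C(C)=C/CC[C@@]1(C)C=Cc2cc(O[Si](C(C)C)(C(C)C)C(C)C)cc(C)c2O1
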